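## Structural features

The target is a macrocyclic bis(bibenzyl) of the marchantin type. Four benzene rings (A, the methoxy arene; B, the meta-linked arene; C, the phenol ring; D, the para-linked arene) are joined in an 18-membered ring by two CH2CH2 bridges (A to D, B to C) and two diaryl ether oxygens (A to B, C to D). Ring A is 1,2,3-trisubstituted: OMe at C1, the ether oxygen to ring B at C2 and the ethano bridge at C3, so the A–B ether oxygen is flanked on both sides. Ring C carries a free OH para to its bridge and ortho to the ether oxygen to ring D; rings B and D are plain meta and para spacers. There is no stereocentre, so no neighbouring stereocentres have to be related; the problems are regiochemical and entropic. Fragile points are the electron-rich phenol of ring C, the benzylic CH2 groups, and the need to tell the ring A methyl ether from the ring C phenol at the end. The real difficulty is the flanked C2–O bond of ring A, which resists SNAr and Ullmann chemistry, together with closing an 18-membered ring. The plan exploits the vicinal oxygen pattern at C1 and C2 of ring A: C1–O maps onto the carbonyl and C2 onto the diazo carbon of an ortho-quinone diazide, so a carbenoid at C2 can take up the ring B phenol while ring A aromatises and releases its C1 oxygen as a phenol.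

## Logic of the disconnections

21 to 20: the isopropyl C–O bond on ring C is cut last. An isopropyl ether survives base, hydrogenation, nitrous acid, fluoride and the rhodium step, and keeps the ring C oxygen distinct from the ring A oxygen. The forward step needs a Lewis acid that removes a secondary alkyl group but leaves the methyl ether and both diaryl ethers.

20 to 19: the O–CH3 bond on ring A is cut. The key step necessarily delivers the C1 oxygen of ring A as a free phenol, and it is the only OH in 19, so the methylation needs no selectivity.

19 to 18: the bond between C2 of ring A and the ring B oxygen is cut. This opens the macrocycle and makes the most hindered bond the ring-forming one. The gain is an open chain in which every other bond is already in place. The demand is a carbenoid generated without light, which must take the intramolecular O–H in preference to ring contraction, arylation of ring D and intermolecular capture.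

18 to 17 to 15: the O–Si bond on ring B and the C2–N bond of the diazo group are cut back to a silyl ether and an ortho-aminophenol. The silyl ether keeps the ring B phenol away from nitrous acid and from the diazonium ion. The forward steps must diazotise without losing the silyl group, and then remove it without triggering azo coupling.

15 to 14, then 14 to 11 + 13: both ethano bridges, the amine and the ring A phenol are traced back to two C=C bonds, a nitro group and a benzyl ether, all handled by one hydrogenation. The B–C double bond is then cut by a Wittig disconnection. Ring B enters only here, carrying its silyl ether, because that group would not survive the fluoride and hot carbonate of the SNAr step. The base must tolerate a nitroarene and the silyl ether.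

11 to 10 to 9 + 5: the benzylic C–P bond is traced to a benzylic alcohol, and the A–D double bond is cut by a second Wittig disconnection. 5 carries its two bridge carbons at different oxidation levels (CHO on ring D, CH2OH on ring C), so they react in sequence without protecting groups. The ylide of 9 must tolerate a free alcohol, and the phosphonium formation must tolerate nitro, stilbene and benzyl ether.

5 to 3 + 4, 3 to 2 to 1: the bond between the ring C oxygen and ring D is cut (SNAr on a para-formyl aryl fluoride). 3 comes from 1 by selective alkylation of the more acidic 4-OH and reduction of the aldehyde. Reducing before the SNAr step is what differentiates the two bridge carbons.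

9 to 8 to 7 to 6, and 13 to 12: the ring A ylide precursor is cut at C–P, then taken back through the alcohol and the benzyl ether to 6. The benzyl group costs no extra removal step. 13 is the silyl ether of 12.

## Other disconnections considered

Alternative 1: The cut is the bond between ring D and the neighbouring CH2 of the A–D bridge, made by ring expansion and not by ring closure.
- Forward step: a 17-membered macrocycle A1, in which rings A and D share one sp2 carbon bearing an exocyclic methylene, would be treated with PhI(OH)OTs in aqueous methanol. The trivalent iodine reagent adds to the terminal CH2, methanol caps the diaryl cation, and ring D shifts to the CH2 carbon as iodobenzene leaves. Hydrolysis would give the 18-membered deoxybenzoin A2.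
- In favour: oxidative 1,2-aryl shifts of 1,1-diarylethenes are an established reaction class. The new bond is C–C and the expansion from 17 to 18 atoms should relieve strain. Migration of the other aryl group would be harmless, since both ketone regioisomers give the same CH2CH2 bridge after deoxygenation. An acyl carbon at C3 of ring A in the early intermediates would also activate C2 for SNAr, so the crowded ether could be made by substitution; on this structural point the alternative is the better plan. The methyl ether is present from the start.
- Against: A1 must first be built, which needs a separate macrocyclisation to a smaller, stiffer ring and methylenation of a doubly ortho-flanked diaryl ketone. Four electron-rich arenes meet an oxidising iodine reagent. After A2 the carbonyl and the benzyl group must still go, though perhaps in one hydrogenolysis, which would equal or beat the two closing steps here.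
- Comparison: mechanistically a cationic rearrangement with good precedent replaces a carbenoid step without direct precedent, which is an advantage. In step economy it is longer, because closure, methylenation, rearrangement and deoxygenation replace the single step from 18 to 19.

Alternative 2: The cut is the unhindered ether bond between the ring D oxygen and C3 of ring C.
- Forward step: the open bis(dihalophenol) A3 (ring C a 2,6-dibromophenol, ring D a 2,6-dichlorophenol) would be oxidised at an anode. The oxidised ring C is captured at a bromine-bearing ortho carbon by the ring D phenol oxygen. Zinc in the same pot would reduce the bromo dienone, with loss of bromide, to the macrocycle A4. Hydrogenolysis of the three halogens would then give the target directly.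
- In favour: it follows the presumed biosynthetic phenol coupling, and anodic coupling of dihalophenols with zinc reduction is a known way to diaryl ethers. The C and D phenols need no protecting groups. The end game is one step against two here, a point on which it is better.
- Against: the ring is closed at the ether that SNAr makes easily (step 3 here), while the flanked C2–O bond of ring A is left to conventional coupling on an ortho,ortho-disubstituted arene. Four halogens must be placed on two phenol rings before the fragments are joined, and removed afterwards. The two dihalophenols differ only modestly in oxidation potential, so homo-coupling, oligomerisation and over-oxidation are likely competitors. Electrochemical equipment is needed.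
- Comparison: structurally the chosen plan spends its key step on the hard bond and this one on the easy bond. Mechanistically both are C–O macrocyclisations, and this one has the closer precedent. In step economy its shorter end game is offset by the halogenation steps and the extra work for the crowded ether.

Alternative 3: The cut is the bond between C1 of ring C and the adjacent carbon of the B–C bridge, with that carbon at the ketone level.
- Forward step: the ring B arylacetic acid A5 would be converted with trifluoroacetic anhydride at high dilution into its mixed anhydride. This would acylate ring C para to the isopropoxy group in a Friedel–Crafts macrocyclisation and give the deoxybenzoin A6. Deoxygenation and BCl3 cleavage of the isopropyl ether would follow.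
- In favour: ring C needs no handle (a C–H bond is used) and A5 is assembled convergently. Acylation of alkoxyarenes by arylacetic acids under such conditions is known. The methyl ether is present throughout, and the two-step end game equals that of the chosen plan.
- Against: selectivity rests on electronic bias alone. The position para to the aryloxy group of ring C, the free position para to OMe on ring A and the positions ortho to oxygen on ring D are all nucleophilic, and intermolecular acylation competes with an 18-membered closure. The mixed anhydride can collapse to a ketene. The acidic medium may attack the isopropyl ether. The crowded ring A ether must again be made beforehand.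
- Comparison: this alternative is the equal or the better in precedent and in the simplicity of its ring C fragment. The chosen step has a built-in selectivity element (one O–H, one carbenoid) that the acylation lacks, and it forms the hardest bond in the same operation that closes the ring.

Key step: step 14

Assumption: the stilbene-type intermediates 10, 11 and 14 are carried as mixtures of double-bond isomers, since both double bonds are saturated in step 11; the target has no stereocentre.

## Route

Step 1
Reactants: 1 3,4-dihydroxybenzaldehyde
Product: 2 3-hydroxy-4-(propan-2-yloxy)benzaldehyde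
Conditions: 2-bromopropane (1.2 equiv), K2CO3 (1.0 equiv), DMF, 50 °C
Reagents that add atoms: 2-bromopropane, CC(C)Br
Why: Williamson ether synthesis; the 4-OH para to the formyl group is the more acidic hydroxyl, so one equivalent of carbonate should ionise and alkylate it in preference to the 3-OH.

Step 2
Reactants: 2 3-hydroxy-4-(propan-2-yloxy)benzaldehyde
Product: 3 5-(hydroxymethyl)-2-(propan-2-yloxy)phenol
Conditions: NaBH4, MeOH, 0 °C
Reagents that add atoms: none
Why: Borohydride reduction of the aldehyde; putting ring C at the alcohol level before the SNAr step lets the two bridge carbons of the C–D unit (CH2OH on ring C, CHO on ring D) be addressed one after the other without protecting groups.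

Step 3
Reactants: 3 5-(hydroxymethyl)-2-(propan-2-yloxy)phenol; 4 4-fluorobenzaldehyde
Product: 5 4-[5-(hydroxymethyl)-2-(propan-2-yloxy)phenoxy]benzaldehyde
Conditions: K2CO3, DMF, 110 °C
Reagents that add atoms: none
Why: SNAr on the para-formyl-activated aryl fluoride; carbonate ionises only the phenol and not the benzylic alcohol, so arylation should occur at the ring C phenol oxygen and give the C–D diaryl ether.

Step 4
Reactants: 6 3-hydroxy-2-nitrobenzaldehyde
Product: 7 3-(benzyloxy)-2-nitrobenzaldehyde
Conditions: BnBr, K2CO3, DMF, rt
Reagents that add atoms: benzyl bromide, BrCc1ccccc1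
Why: Williamson benzylation of the acidic nitrophenol; the benzyl group keeps a phenoxide out of both Wittig steps and needs no separate removal, since it falls in the hydrogenation of step 11.

Step 5
Reactants: 7 3-(benzyloxy)-2-nitrobenzaldehyde
Product: 8 [3-(benzyloxy)-2-nitrophenyl]methanol
Conditions: NaBH4, MeOH–THF, 0 °C
Reagents that add atoms: none
Why: Borohydride reduction; NaBH4 reduces the aldehyde and leaves the nitro group and the benzyl ether untouched.

Step 6
Reactants: 8 [3-(benzyloxy)-2-nitrophenyl]methanol
Product: 9 {[3-(benzyloxy)-2-nitrophenyl]methyl}triphenylphosphonium bromide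
Conditions: PPh3·HBr, MeCN, reflux
Reagents that add atoms: triphenylphosphine hydrobromide, Br.c1ccc(cc1)P(c1ccccc1)c1ccccc1
Why: Direct conversion of a benzylic alcohol into its phosphonium salt (bromide formed in situ, then quaternisation of PPh3); the ortho-nitro group slows ionisation, so prolonged reflux is planned.

Step 7
Reactants: 9 {[3-(benzyloxy)-2-nitrophenyl]methyl}triphenylphosphonium bromide; 5 4-[5-(hydroxymethyl)-2-(propan-2-yloxy)phenoxy]benzaldehyde
Product: 10 [3-(4-{2-[3-(benzyloxy)-2-nitrophenyl]ethenyl}phenoxy)-4-(propan-2-yloxy)phenyl]methanol, mixture of E and Z isomers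
Conditions: K2CO3, 18-crown-6 (cat.), CH2Cl2, reflux
Reagents that add atoms: none
Why: Wittig olefination with the nitro-stabilised benzylic ylide under mild solid–liquid conditions that tolerate the free benzylic alcohol; the double-bond geometry does not matter because the bond is hydrogenated in step 11.

Step 8
Reactants: 10 [3-(4-{2-[3-(benzyloxy)-2-nitrophenyl]ethenyl}phenoxy)-4-(propan-2-yloxy)phenyl]methanol
Product: 11 {[3-(4-{2-[3-(benzyloxy)-2-nitrophenyl]ethenyl}phenoxy)-4-(propan-2-yloxy)phenyl]methyl}triphenylphosphonium bromide, mixture of E and Z isomers
Conditions: PPh3·HBr, MeCN, reflux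
Reagents that add atoms: triphenylphosphine hydrobromide, Br.c1ccc(cc1)P(c1ccccc1)c1ccccc1
Why: The same alcohol-to-phosphonium conversion as in step 6, here on a para-alkoxybenzylic alcohol that ionises readily; nitro group, benzyl ether, isopropyl ether and stilbene are expected to tolerate the reagent.

Step 9
Reactants: 12 3-hydroxybenzaldehyde
Product: 13 3-{[tri(propan-2-yl)silyl]oxy}benzaldehyde
Conditions: TIPSCl, imidazole, DMF, rt
Reagents that add atoms: chlorotri(propan-2-yl)silane, CC(C)[Si](Cl)(C(C)C)C(C)C
Why: Imidazole-promoted silylation of a phenol; the bulky triisopropylsilyl ether is chosen because it must survive a strong-base Wittig step, hydrogenation and acidic diazotisation and still leave with fluoride.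

Step 10
Reactants: 11 the ring C phosphonium bromide; 13 3-{[tri(propan-2-yl)silyl]oxy}benzaldehyde
Product: 14 1-(benzyloxy)-2-nitro-3-{2-[4-(2-(propan-2-yloxy)-5-{2-[3-(triisopropylsilyloxy)phenyl]ethenyl}phenoxy)phenyl]ethenyl}benzene, mixture of double-bond isomers
Conditions: NaHMDS, THF, −78 °C to rt
Reagents that add atoms: none
Why: Wittig olefination of the semi-stabilised ylide of 11 with aldehyde 13; ring B is introduced only now because its silyl ether would not survive the fluoride and hot carbonate of step 3.

Step 11
Reactants: 14 the bis-stilbene
Product: 15 2-amino-3-{2-[4-(2-(propan-2-yloxy)-5-{2-[3-(triisopropylsilyloxy)phenyl]ethyl}phenoxy)phenyl]ethyl}phenol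
Conditions: H2 (3 bar), 10% Pd/C, EtOAc–EtOH, rt; product kept under argon
Reagents that add atoms: none
Why: Catalytic hydrogenation should saturate both stilbene double bonds, reduce the nitro group to the amine and hydrogenolyse the benzyl ether in one operation, while the aryl silyl ether, isopropyl ether and diaryl ether are inert; the air-sensitive aminophenol is used at once.

Step 12
Reactants: 15 the ring A ortho-aminophenol
Product: 17 6-diazo-5-{2-[4-(2-(propan-2-yloxy)-5-{2-[3-(triisopropylsilyloxy)phenyl]ethyl}phenoxy)phenyl]ethyl}cyclohexa-2,4-dien-1-one, via diazonium chloride 16 (not isolated)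
Conditions: isoamyl nitrite (1.1 equiv), HCl in EtOH (2.2 equiv), THF, −10 °C, dark; then cold aq NaHCO3, extraction into CH2Cl2
Reagents that add atoms: isoamyl nitrite, CC(C)CCON=O
Why: Diazotisation of an ortho-aminophenol followed by deprotonation of the 2-hydroxyarenediazonium ion gives the neutral ortho-quinone diazide, a classical transformation; the ring B phenol stays silylated so that it can be neither C-nitrosated nor azo-coupled by the diazonium ion.

Step 13
Reactants: 17 the silylated ortho-quinone diazide
Product: 18 6-diazo-5-{2-[4-(5-[2-(3-hydroxyphenyl)ethyl]-2-(propan-2-yloxy)phenoxy)phenyl]ethyl}cyclohexa-2,4-dien-1-one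
Conditions: TBAF–AcOH (1:1, 1.1 equiv), THF, 0 °C, dark
Reagents that add atoms: none
Why: Fluoride cleavage of an aryl silyl ether; buffering with acetic acid keeps the liberated phenol protonated, so azo coupling with the weakly electrophilic diazo-oxide is not expected, and the diazo-oxide should be inert to buffered fluoride.

Step 14
Reactants: 18 the open-chain ortho-quinone diazide with free ring B phenol
Product: 19 the 18-membered macrocycle with free ring A phenol (OH at C1, ring B oxygen at C2, bridge at C3) and ring C isopropyl ether
Conditions: Rh2(OAc)4 (2 mol %), CH2Cl2, 25 °C, syringe-pump addition of 18 over 12 h to about 1 mM, argon, dark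
Reagents that add atoms: none
Why: Proposed new method: Rh2(OAc)4 should take N2 out of 18 and give an electrophilic rhodium carbenoid at C2 of ring A; the ring B phenol oxygen attacks it to form an oxonium ylide, and a proton shift to the former carbonyl oxygen releases the catalyst and aromatises ring A as the 2-aryloxyphenol. The closest known reaction type is the Rh2(OAc)4-catalysed O–H insertion of diazonaphthoquinones into alcohols and phenols, together with carbenoid O–H insertion macrocyclisations of diazo carbonyl compounds; new here is a simple ortho-benzoquinone diazide used for a ring-forming aryl ether synthesis. The 18-membered ring is closed end to end by this one C–O bond, under pseudo-high dilution so that the carbenoid meets its own phenol first. No stereocentre is formed. The insertion has to outrun four paths: Wolff-type contraction to a ketene, attack on the ortho C–H of ring D (which, contrary to a first impression that no C–H is in reach, would close a six-membered ring to a 9,10-dihydrophenanthrene), capture by water, and capture by the phenol of the product. A metal-bound carbenoid made without light disfavours the ketene path, the substrate holds only one free O–H, ylide formation at oxygen is normally faster than attack on an arene position meta to the ring D ether oxygen, and dry solvent with a low stationary concentration limits the intermolecular paths. Gain of aromaticity makes the insertion irreversible, and the crowded ether is formed at a two-coordinate carbon and not by substitution on a hindered arene.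

Step 15
Reactants: 19 the macrocyclic ring A phenol
Product: 20 the macrocycle with ring A methyl ether and ring C isopropyl ether
Conditions: MeI, K2CO3, acetone, 50 °C
Reagents that add atoms: iodomethane, CI
Why: Williamson O-methylation; 19 has a single free OH, the ring A phenol created in the key step, so no selectivity question arises.

Step 16
Reactants: 20 the macrocyclic methyl isopropyl diether
Product: 21 the target, CNP0309263.0
Conditions: BCl3 (1 M in CH2Cl2), CH2Cl2, −78 to 0 °C; then MeOH, H2O
Reagents that add atoms: none
Why: Lewis-acid dealkylation; BCl3 cleaves secondary alkyl aryl ethers at low temperature through a carbocation-like path well before it attacks methyl aryl ethers or diaryl ethers, which should free the ring C phenol.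

## Compound list

1 | 3,4-dihydroxybenzaldehyde | O=Cc1ccc(O)c(O)c1 | starting material
2 | 3-hydroxy-4-(propan-2-yloxy)benzaldehyde | O=Cc1ccc(OC(C)C)c(O)c1 | intermediate
3 | 5-(hydroxymethyl)-2-(propan-2-yloxy)phenol | OCc1ccc(OC(C)C)c(O)c1 | intermediate
4 | 4-fluorobenzaldehyde | O=Cc1ccc(F)cc1 | starting material
5 | 4-[5-(hydroxymethyl)-2-(propan-2-yloxy)phenoxy]benzaldehyde | OCc1ccc(OC(C)C)c(Oc2ccc(C=O)cc2)c1 | intermediate
6 | 3-hydroxy-2-nitrobenzaldehyde | O=Cc1cccc(O)c1[N+](=O)[O-] | starting material
7 | 3-(benzyloxy)-2-nitrobenzaldehyde | O=Cc1cccc(OCc2ccccc2)c1[N+](=O)[O-] | intermediate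
8 | [3-(benzyloxy)-2-nitrophenyl]methanol | OCc1cccc(OCc2ccccc2)c1[N+](=O)[O-] | intermediate
9 | {[3-(benzyloxy)-2-nitrophenyl]methyl}triphenylphosphonium bromide | [Br-].[O-][N+](=O)c1c(OCc2ccccc2)cccc1C[P+](c1ccccc1)(c1ccccc1)c1ccccc1 | intermediate
10 | [3-(4-{2-[3-(benzyloxy)-2-nitrophenyl]ethenyl}phenoxy)-4-(propan-2-yloxy)phenyl]methanol, E/Z mixture | OCc1ccc(OC(C)C)c(Oc2ccc(C=Cc3cccc(OCc4ccccc4)c3[N+](=O)[O-])cc2)c1 | intermediate
11 | {[3-(4-{2-[3-(benzyloxy)-2-nitrophenyl]ethenyl}phenoxy)-4-(propan-2-yloxy)phenyl]methyl}triphenylphosphonium bromide, E/Z mixture | [Br-].CC(C)Oc1ccc(C[P+](c2ccccc2)(c2ccccc2)c2ccccc2)cc1Oc1ccc(C=Cc2cccc(OCc3ccccc3)c2[N+](=O)[O-])cc1 | intermediate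
12 | 3-hydroxybenzaldehyde | O=Cc1cccc(O)c1 | starting material
13 | 3-{[tri(propan-2-yl)silyl]oxy}benzaldehyde | O=Cc1cccc(O[Si](C(C)C)(C(C)C)C(C)C)c1 | intermediate
14 | 1-(benzyloxy)-2-nitro-3-{2-[4-(2-(propan-2-yloxy)-5-{2-[3-(triisopropylsilyloxy)phenyl]ethenyl}phenoxy)phenyl]ethenyl}benzene, mixture of double-bond isomers | CC(C)Oc1ccc(C=Cc2cccc(O[Si](C(C)C)(C(C)C)C(C)C)c2)cc1Oc1ccc(C=Cc2cccc(OCc3ccccc3)c2[N+](=O)[O-])cc1 | intermediate
15 | 2-amino-3-{2-[4-(2-(propan-2-yloxy)-5-{2-[3-(triisopropylsilyloxy)phenyl]ethyl}phenoxy)phenyl]ethyl}phenol | Nc1c(O)cccc1CCc1ccc(Oc2cc(CCc3cccc(O[Si](C(C)C)(C(C)C)C(C)C)c3)ccc2OC(C)C)cc1 | intermediate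
16 | 2-hydroxy-6-{2-[4-(2-(propan-2-yloxy)-5-{2-[3-(triisopropylsilyloxy)phenyl]ethyl}phenoxy)phenyl]ethyl}benzenediazonium chloride | [Cl-].N#[N+]c1c(O)cccc1CCc1ccc(Oc2cc(CCc3cccc(O[Si](C(C)C)(C(C)C)C(C)C)c3)ccc2OC(C)C)cc1 | intermediate (not isolated)
17 | 6-diazo-5-{2-[4-(2-(propan-2-yloxy)-5-{2-[3-(triisopropylsilyloxy)phenyl]ethyl}phenoxy)phenyl]ethyl}cyclohexa-2,4-dien-1-one | O=C1C=CC=C(CCc2ccc(Oc3cc(CCc4cccc(O[Si](C(C)C)(C(C)C)C(C)C)c4)ccc3OC(C)C)cc2)C1=[N+]=[N-] | intermediate
18 | 6-diazo-5-{2-[4-(5-[2-(3-hydroxyphenyl)ethyl]-2-(propan-2-yloxy)phenoxy)phenyl]ethyl}cyclohexa-2,4-dien-1-one | O=C1C=CC=C(CCc2ccc(cc2)Oc2cc(ccc2OC(C)C)CCc2cccc(O)c2)C1=[N+]=[N-] | intermediate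
19 | 18-membered macrocycle, ring A phenol (OH at C1, ring B oxygen at C2), ring C isopropyl ether | Oc1cccc2c1Oc1cccc(c1)CCc1ccc(OC(C)C)c(c1)Oc1ccc(cc1)CC2 | intermediate
20 | 18-membered macrocycle, ring A methyl ether, ring C isopropyl ether | COc1cccc2c1Oc1cccc(c1)CCc1ccc(OC(C)C)c(c1)Oc1ccc(cc1)CC2 | intermediate
21 | CNP0309263.0: 18-membered macrocycle, ring A methyl ether, ring C free phenol | COc1cccc2c1Oc1cccc(c1)CCc1ccc(O)c(c1)Oc1ccc(cc1)CC2 | target

## Step count and least certain steps

Total: 16 steps. Longest linear sequence: 12 steps (1, 2, 3, 7, 8, 10, 11, 12, 13, 14, 15, 16 from compound 1; the ring A branch through steps 4 to 6 is equally long). Ring B enters in one step (9).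

Step 14 (key step, proposed new method). The carbenoid is most likely to be diverted: by ring contraction to a ketene, by attack on the ortho C–H of ring D with six-membered ring closure, or by intermolecular O–H insertion (another molecule, the phenol of the product, traces of water). The effective molarity of an 18-membered closure is low. The fallback uses known chemistry and sets out from 15. Diazotisation as in step 12 without neutralisation, followed by KI, should give in a Sandmeyer-type iodination the iodophenol 2-iodo-3-{2-[4-(2-(propan-2-yloxy)-5-{2-[3-(triisopropylsilyloxy)phenyl]ethyl}phenoxy)phenyl]ethyl}phenol F1. Methylation (MeI, K2CO3, acetone) gives its methyl ether F2. Buffered TBAF frees the ring B phenol to give the iodoanisole phenol F3. An intramolecular Ullmann-type diaryl ether coupling at high dilution (CuI, picolinic acid, K3PO4, DMSO, 90 °C) closes the ring and rejoins the route at 20. Its weak point is the doubly ortho-flanked aryl iodide, which is why it is the reserve and not the main plan.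

Step 13. Phenoxide formed during fluoride cleavage may couple with the diazo-oxide, or the diazide may lose nitrogen on handling in a basic medium. The fallback sets out from 15 and unmasks the phenol at the diazonium stage, under acid. Diazotisation with tert-butyl nitrite and HBF4·OEt2 in THF gives the silylated diazonium tetrafluoroborate F4. HF·pyridine in MeCN at 0 °C removes the silyl group while ring A stays a non-coupling diazonium ion, giving the desilylated diazonium tetrafluoroborate F5. Cold aqueous NaHCO3 then gives 18 directly.

Step 12. The very lipophilic amine salt may be nitrosated incompletely, so that free amine couples with diazonium ion, and the silyl ether may be partly lost in the acidic medium. The fallback sets out from 15 and reverses the order. TBAF gives the amino diphenol 2-amino-3-{2-[4-(5-[2-(3-hydroxyphenyl)ethyl]-2-(propan-2-yloxy)phenoxy)phenyl]ethyl}phenol F6. It is diazotised homogeneously with one equivalent of NaNO2 in aqueous HCl–THF at 0 °C, where N-nitrosation of the amine should outpace C-nitrosation of the phenol and azo coupling is suppressed at low pH. Neutralisation gives 18, and step 13 is skipped.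

Step 6. Substitution at the protonated alcohol may stall because the ortho-nitro group disfavours ionisation, and prolonged heating with HBr may start to attack the benzyl ether. The fallback sets out from 8. Appel bromination (CBr4, PPh3, CH2Cl2, 0 °C) gives the benzylic bromide 1-(benzyloxy)-3-(bromomethyl)-2-nitrobenzene F7. Quaternisation with PPh3 in toluene at reflux gives 9.

## Further compounds

F1 | step 14 | 2-iodo-3-{2-[4-(2-(propan-2-yloxy)-5-{2-[3-(triisopropylsilyloxy)phenyl]ethyl}phenoxy)phenyl]ethyl}phenol | Oc1cccc(CCc2ccc(Oc3cc(CCc4cccc(O[Si](C(C)C)(C(C)C)C(C)C)c4)ccc3OC(C)C)cc2)c1I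
F2 | step 14 | 2-iodo-1-methoxy-3-{2-[4-(2-(propan-2-yloxy)-5-{2-[3-(triisopropylsilyloxy)phenyl]ethyl}phenoxy)phenyl]ethyl}benzene | COc1cccc(CCc2ccc(Oc3cc(CCc4cccc(O[Si](C(C)C)(C(C)C)C(C)C)c4)ccc3OC(C)C)cc2)c1I
F3 | step 14 | 3-{2-[3-(4-[2-(2-iodo-3-methoxyphenyl)ethyl]phenoxy)-4-(propan-2-yloxy)phenyl]ethyl}phenol | COc1cccc(CCc2ccc(Oc3cc(CCc4cccc(O)c4)ccc3OC(C)C)cc2)c1I
F4 | step 13 | 2-hydroxy-6-{2-[4-(2-(propan-2-yloxy)-5-{2-[3-(triisopropylsilyloxy)phenyl]ethyl}phenoxy)phenyl]ethyl}benzenediazonium tetrafluoroborate | F[B-](F)(F)F.N#[N+]c1c(O)cccc1CCc1ccc(Oc2cc(CCc3cccc(O[Si](C(C)C)(C(C)C)C(C)C)c3)ccc2OC(C)C)cc1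
F5 | step 13 | 2-hydroxy-6-{2-[4-(5-[2-(3-hydroxyphenyl)ethyl]-2-(propan-2-yloxy)phenoxy)phenyl]ethyl}benzenediazonium tetrafluoroborate | F[B-](F)(F)F.N#[N+]c1c(O)cccc1CCc1ccc(Oc2cc(CCc3cccc(O)c3)ccc2OC(C)C)cc1
F6 | step 12 | 2-amino-3-{2-[4-(5-[2-(3-hydroxyphenyl)ethyl]-2-(propan-2-yloxy)phenoxy)phenyl]ethyl}phenol | Nc1c(O)cccc1CCc1ccc(Oc2cc(CCc3cccc(O)c3)ccc2OC(C)C)cc1
F7 | step 6 | 1-(benzyloxy)-3-(bromomethyl)-2-nitrobenzene | BrCc1cccc(OCc2ccccc2)c1[N+](=O)[O-]
A1 | alternative 1 | 17-membered macrocyclic 1,1-diarylethene, exocyclic methylene between rings A and D, ring C benzyl ether | COc1cccc2c1Oc1cccc(c1)CCc1ccc(OCc3ccccc3)c(c1)Oc1ccc(cc1)C2=C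
A2 | alternative 1 | 18-membered deoxybenzoin, carbonyl on ring A, ring C benzyl ether | COc1cccc2c1Oc1cccc(c1)CCc1ccc(OCc3ccccc3)c(c1)Oc1ccc(cc1)CC2=O
A3 | alternative 2 | open bis(dihalophenol): ring C 2,6-dibromophenol, ring D 2,6-dichlorophenol | COc1cccc(CCc2cc(Cl)c(O)c(Cl)c2)c1Oc1cccc(CCc2cc(Br)c(O)c(Br)c2)c1
A4 | alternative 2 | bromo-dichloro macrocycle | COc1cccc2c1Oc1cccc(c1)CCc1cc(Br)c(O)c(c1)Oc1c(Cl)cc(cc1Cl)CC2
A5 | alternative 3 | open ring B arylacetic acid with 2-(propan-2-yloxy)phenoxy ring C | COc1cccc(CCc2ccc(Oc3ccccc3OC(C)C)cc2)c1Oc1cccc(CC(O)=O)c1
A6 | alternative 3 | macrocyclic deoxybenzoin, carbonyl on ring C, ring C isopropyl ether | COc1cccc2c1Oc1cccc(c1)CC(=O)c1ccc(OC(C)C)c(c1)Oc1ccc(cc1)CC2
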